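Ring B is disconnected at C6–C7 and C8–C9. In the forward sense C6 (the future carbonyl) is an aldehyde and C9 (the side-chain methine) the β-carbon of an enoate, both on a ring A that already carries the quaternary C10 and the 2α,3β-dichloride; the C7–C8(=C17) unit is delivered as 2,3-bis(pinacolboryl)propene. In one flask allylboration joins C7 to C6 and rhodium-catalysed conjugate addition of the remaining alkenylboronate joins C8 to C9, closing ring B with the exocyclic methylene and the C9 configuration in place. Ring A comes from an oxazolidinone alkylation, two lactone alkylations, ring-closing metathesis and a chlorolactonisation; an auxiliary aldol and imide closure finish.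

Key step: step 12

Remark: labdane numbering is used for all intermediates (ring A: C1–C5 and C10; ring B: C5–C10; C17 exocyclic methylene; C11–C12 side chain; C13–C16 succinimide), and α/β refer to the faces of the final decalin. C6 of 22, 23 and 24 is an epimer mixture of no consequence, since it is oxidised to the ketone.

Step 1
Reactants: 1 3,3-dimethylpent-4-enoic acid; 2 (R)-4-benzyl-1,3-oxazolidin-2-one
Product: 3 (4R)-4-benzyl-3-(3,3-dimethylpent-4-enoyl)-1,3-oxazolidin-2-one
Conditions: t-BuCOCl, Et3N, THF, −20 °C; then 2, LiCl, rt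
Reagents that add atoms: none
Why: N-acylation of the oxazolidinone through the mixed pivalic anhydride, which is attacked at its less hindered carbonyl.

Step 2
Reactants: 3; 4 tert-butyl bromoacetate
Product: 5 (4R)-4-benzyl-3-[(2R)-2-(2-tert-butoxy-2-oxoethyl)-3,3-dimethylpent-4-enoyl]-1,3-oxazolidin-2-one
Conditions: NaN(SiMe3)2, THF, −78 °C; then 4, −78 → −30 °C
Reagents that add atoms: none
Why: Auxiliary-controlled (Evans) enolate alkylation in which the chelated (Z)-sodium enolate is alkylated on the face away from the benzyl group, which sets C5.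

Step 3
Reactants: 5
Product: 7 (4R)-4-(2-methylbut-3-en-2-yl)oxolan-2-one, via hydroxy ester 6 (not isolated)
Conditions: LiBH4, MeOH (1 equiv), THF, 0 °C; then TsOH·H2O (cat.), toluene, 80 °C
Reagents that add atoms: none
Why: Reductive cleavage of the imide gives the C6 primary alcohol and spares the tert-butyl ester, and acid-catalysed lactonisation then closes the γ-lactone (C9 carbonyl, C6 methylene) without touching C5.

Step 4
Reactants: 7
Product: 8 (3S,4R)-3-methyl-4-(2-methylbut-3-en-2-yl)oxolan-2-one (3,4-trans)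
Conditions: LiN(i-Pr)2, THF, −78 °C; then MeI
Reagents that add atoms: iodomethane, CI
Why: Lactone enolate alkylation, in which iodomethane enters C10 trans to the bulky substituent on C5.

Step 5
Reactants: 8; 9 allyl bromide
Product: 10 (3S,4S)-3-methyl-4-(2-methylbut-3-en-2-yl)-3-(prop-2-en-1-yl)oxolan-2-one
Conditions: LiN(i-Pr)2, THF, −78 °C; then 9, DMPU, −78 → −20 °C
Reagents that add atoms: none
Why: Second lactone enolate alkylation, again anti to the C5 substituent, so that the allyl group (C1–C2) ends trans and the methyl cis to it, which fixes the quaternary C10.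

Step 6
Reactants: 10
Product: 11 trans-fused 4,4,7a-trimethyl-3a,4,7,7a-tetrahydro-2-benzofuran-1(3H)-one (ring A with C2=C3; 5α-H and 10β-CH3)
Conditions: RuCl2(=CHPh)(H2IMes)(PCy3) (second-generation Grubbs catalyst, 5 mol %), toluene (5 mM), 80 °C
Reagents that add atoms: none
Why: Ring-closing metathesis between the allyl group and the vinyl group on C4 closes ring A as the C2=C3 cyclohexene, the trans ring fusion being inherited from 10.

Step 7
Reactants: 11
Product: 13 4-chloro-2-(hydroxymethyl)-1,3,3-trimethyl-6-oxabicyclo[3.2.1]octan-7-one (3β-Cl and lactone oxygen on C2α), via lithium hydroxy carboxylate 12 (not isolated)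
Conditions: LiOH·H2O (1.05 equiv), THF/H2O, 50 °C; then 1,3-dichloro-5,5-dimethylhydantoin (0.55 equiv), MeCN/H2O, 0 °C; dilute HCl work-up
Reagents that add atoms: lithium hydroxide, [Li+].[OH-]; 1,3-dichloro-5,5-dimethylhydantoin, CC1(C)N(Cl)C(=O)N(Cl)C1=O
Why: Chlorolactonisation (halolactonisation) of the C9 carboxylate, which attacks C2 in a 5-exo mode from the α-face, anti to a β-chloronium ion and away from neopentyl C3, so that chlorine is placed on C3β and oxygen on C2α.

Step 8
Reactants: 13; 14 ethyl (triphenylphosphoranylidene)acetate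
Product: 16 ethyl (2E)-3-[4-chloro-5-hydroxy-2-(hydroxymethyl)-1,3,3-trimethylcyclohexyl]prop-2-enoate (2α-OH and 3β-Cl), via bridged lactol 15 (not isolated)
Conditions: i-Bu2AlH (2.2 equiv), CH2Cl2, −78 °C; then 14, toluene, 90 °C
Reagents that add atoms: none
Why: Partial reduction to the lactol followed by Wittig olefination of its open hydroxy aldehyde with the stabilised ylide gives the (E)-enoate (C9=C11–C12) under neutral conditions, which avoid epoxide closure of the chlorohydrin and oxa-Michael addition.

Step 9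
Reactants: 16
Product: 17 ethyl (2E)-3-[4-chloro-2-formyl-5-hydroxy-1,3,3-trimethylcyclohexyl]prop-2-enoate
Conditions: TEMPO (10 mol %), PhI(OAc)2 (1.1 equiv), CH2Cl2, rt
Reagents that add atoms: none
Why: Nitroxyl-catalysed oxidation that is selective for the primary C6 alcohol over the secondary C2 alcohol and stops at the aldehyde.

Step 10
Reactants: 17
Product: 18 ethyl (2E)-3-[4,5-dichloro-2-formyl-1,3,3-trimethylcyclohexyl]prop-2-enoate (2α,3β-dichloro)
Conditions: SOCl2 (1.5 equiv), CH2Cl2, 0 °C; then TiCl4 (10 mol %), 0 °C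
Reagents that add atoms: thionyl chloride, ClS(Cl)=O
Why: Deoxychlorination with retention (SNi-type front-side chloride delivery from the chlorosulfite–TiCl4 complex), and participation of the trans 3β-chlorine, with opening of the chloronium ion at the less hindered C2 from the α-face, would lead to the same 2α-chloride.

Step 11
Reactants: 19 propadiene; 20 bis(pinacolato)diboron
Product: 21 2,3-bis(4,4,5,5-tetramethyl-1,3,2-dioxaborolan-2-yl)prop-1-ene
Conditions: Pt(PPh3)4 (3 mol %), toluene, 80 °C, sealed vessel
Reagents that add atoms: none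
Why: Diboration of one C=C bond of the allene catalysed by zerovalent platinum (B–B oxidative addition, insertion, reductive elimination).

Step 12
Reactants: 18; 21
Product: 23 ethyl 2-(2α,3β-dichloro-6-hydroxy-4,4,10-trimethyl-8-methylidene-trans-decalin-9-yl)acetate, via borate boronate 22 (not isolated)
Conditions: Sc(OTf)3 (10 mol %), CH2Cl2, −78 → 0 °C; then in the same flask [Rh(cod)OH]2 (5 mol %), 1,4-dioxane/H2O (10:1), 60 °C
Reagents that add atoms: none
Why: The allylboronate arm of 21 adds to the C6 aldehyde through a closed six-membered chair transition state with allylic transposition (carbonyl allylboration, here accelerated by Sc(OTf)3), which forms C6–C7 and leaves the 2-borylalkene C8=C17 in 22; transmetalation of this alkenylboronate to monovalent rhodium, insertion of the tethered (E)-enoate and protonolysis of the rhodium oxa-π-allyl by water then form C8–C9 (intramolecular Hayashi–Miyaura 1,4-addition), the two events being known reaction types run in sequence as a formal [4+2] annulation. Ring B is closed in the second event by a 6-exo-trig carbometalation. C9 is set in this closure by a chair-like transition state trans-fused to ring A, in which the CH2CO2Et arm takes the equatorial β-position and H9 the axial α-position anti to the axial C10 methyl, while C5 and C10 are carried through unchanged and the C6 carbinol forms as an epimer mixture that the later oxidation removes. The step needs chemoselectivity (allylboron at the aldehyde only, alkenylboron at the enoate only) and 6-exo cyclisation ahead of protodeboronation; the first is inherent in the two boron groups, and the second is favoured by adding the rhodium catalyst only after the aldehyde is consumed, so that the conjugate addition is intramolecular.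

Step 13
Reactants: 23
Product: 24 2-(2α,3β-dichloro-6-hydroxy-4,4,10-trimethyl-8-methylidene-trans-decalin-9-yl)ethanol
Conditions: i-Bu2AlH (3.5 equiv), CH2Cl2, −78 → 0 °C
Reagents that add atoms: none
Why: Hydride reduction of the ester to the C12 primary alcohol, which leaves the secondary chlorides and the 1,1-disubstituted alkene untouched.

Step 14
Reactants: 24
Product: 25 2-(2α,3β-dichloro-4,4,10-trimethyl-8-methylidene-6-oxo-trans-decalin-9-yl)acetaldehyde
Conditions: Dess–Martin periodinane (3 equiv), pyridine, CH2Cl2, 0 °C → rt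
Reagents that add atoms: none
Why: Buffered hypervalent-iodine oxidation of both alcohols gives the C6 ketone and the C12 aldehyde without moving the β,γ-double bond into conjugation.

Step 15
Reactants: 26 3-cyanopropanoic acid; 2 (R)-4-benzyl-1,3-oxazolidin-2-one
Product: 27 (4R)-4-benzyl-3-(3-cyanopropanoyl)-1,3-oxazolidin-2-one
Conditions: t-BuCOCl, Et3N, THF, −20 °C; then 2, LiCl, rt
Reagents that add atoms: none
Why: N-acylation of the oxazolidinone through the mixed pivalic anhydride, the nitrile serving as a latent primary amide that cannot cyclise prematurely.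

Step 16
Reactants: 25; 27
Product: 28 (4R)-4-benzyl-3-[(2R,3S)-2-(cyanomethyl)-4-(2α,3β-dichloro-4,4,10-trimethyl-8-methylidene-6-oxo-trans-decalin-9-yl)-3-hydroxybutanoyl]-1,3-oxazolidin-2-one
Conditions: n-Bu2BOTf, i-Pr2NEt, CH2Cl2, 0 °C; then 25, −78 → 0 °C; pH 7 buffer, MeOH
Reagents that add atoms: none
Why: Evans syn aldol addition, in which the (Z)-boron enolate reacts with the aldehyde (and not the hindered ketone) through a Zimmerman–Traxler transition state on the face dictated by the (R)-auxiliary, which sets C12 (S) and C13 (R).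

Step 17
Reactants: 28
Product: 30 haterumaimide B, via primary amide 29 (not isolated)
Conditions: PtH(PMe2OH)(PMe2O)2H (5 mol %), EtOH/H2O (4:1), 70 °C; then 2-hydroxypyridine (20 mol %), toluene, 60 °C
Reagents that add atoms: water, O
Why: Neutral platinum-catalysed nitrile hydration gives the primary amide, whose nitrogen then attacks the activated N-acyl oxazolidinone carbonyl in a 5-exo acyl substitution that closes the succinimide and releases the auxiliary without base, so that C12 and C13 are not disturbed.

Compound list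
1 | 3,3-dimethylpent-4-enoic acid | C=CC(C)(C)CC(=O)O | starting material
2 | (R)-4-benzyl-1,3-oxazolidin-2-one | O=C1OC[C@@H](Cc2ccccc2)N1 | starting material
3 | (4R)-4-benzyl-3-(3,3-dimethylpent-4-enoyl)-1,3-oxazolidin-2-one | C=CC(C)(C)CC(=O)N1[C@H](Cc2ccccc2)COC1=O | intermediate
4 | tert-butyl bromoacetate | BrCC(=O)OC(C)(C)C | starting material
5 | (4R)-4-benzyl-3-[(2R)-2-(2-tert-butoxy-2-oxoethyl)-3,3-dimethylpent-4-enoyl]-1,3-oxazolidin-2-one | C=CC(C)(C)[C@@H](CC(=O)OC(C)(C)C)C(=O)N1[C@H](Cc2ccccc2)COC1=O | intermediate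
6 | tert-butyl (3R)-3-(hydroxymethyl)-4,4-dimethylhex-5-enoate | C=CC(C)(C)[C@@H](CC(=O)OC(C)(C)C)CO | intermediate
7 | (4R)-4-(2-methylbut-3-en-2-yl)oxolan-2-one | O=C1C[C@H](C(C)(C)C=C)CO1 | intermediate
8 | (3S,4R)-3-methyl-4-(2-methylbut-3-en-2-yl)oxolan-2-one (3,4-trans) | O=C1[C@@H](C)[C@H](C(C)(C)C=C)CO1 | intermediate
9 | allyl bromide (3-bromoprop-1-ene) | C=CCBr | starting material
10 | (3S,4S)-3-methyl-4-(2-methylbut-3-en-2-yl)-3-(prop-2-en-1-yl)oxolan-2-one (allyl trans and methyl cis to the C4 substituent) | O=C1[C@@](C)(CC=C)[C@H](C(C)(C)C=C)CO1 | intermediate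
11 | trans-fused 4,4,7a-trimethyl-3a,4,7,7a-tetrahydro-2-benzofuran-1(3H)-one (ring A with C2=C3; C9 lactone carbonyl, C6 lactone CH2; 5α-H, 10β-CH3) | C[C@]12CC=CC(C)(C)[C@@H]1COC2=O | intermediate
12 | lithium 6-(hydroxymethyl)-1,5,5-trimethylcyclohex-3-ene-1-carboxylate (carboxylate and hydroxymethyl trans) | [Li+].OC[C@H]1C(C)(C)C=CC[C@]1(C)C(=O)[O-] | intermediate
13 | 4-chloro-2-(hydroxymethyl)-1,3,3-trimethyl-6-oxabicyclo[3.2.1]octan-7-one (labdane positions: 3β-Cl, lactone O on C2α, 5α-H, free C6 hydroxymethyl) | OC[C@H]1C(C)(C)[C@@H](Cl)[C@H]2C[C@]1(C)C(=O)O2 | intermediate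
14 | ethyl (triphenylphosphoranylidene)acetate | CCOC(=O)C=P(c1ccccc1)(c1ccccc1)c1ccccc1 | starting material
15 | 4-chloro-2-(hydroxymethyl)-1,3,3-trimethyl-6-oxabicyclo[3.2.1]octan-7-ol (lactol of 13, anomer mixture) | OC[C@H]1C(C)(C)[C@@H](Cl)[C@H]2C[C@]1(C)C(O)O2 | intermediate
16 | ethyl (2E)-3-[4-chloro-5-hydroxy-2-(hydroxymethyl)-1,3,3-trimethylcyclohexyl]prop-2-enoate (2α-OH, 3β-Cl, 5α-H, 10β-CH3) | CCOC(=O)/C=C/[C@@]1(C)C[C@@H](O)[C@H](Cl)C(C)(C)[C@@H]1CO | intermediate
17 | ethyl (2E)-3-[4-chloro-2-formyl-5-hydroxy-1,3,3-trimethylcyclohexyl]prop-2-enoate (2α-OH, 3β-Cl, 5α-H, 10β-CH3) | CCOC(=O)/C=C/[C@@]1(C)C[C@@H](O)[C@H](Cl)C(C)(C)[C@@H]1C=O | intermediate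
18 | ethyl (2E)-3-[4,5-dichloro-2-formyl-1,3,3-trimethylcyclohexyl]prop-2-enoate (2α,3β-dichloro, 5α-H, 10β-CH3) | CCOC(=O)/C=C/[C@@]1(C)C[C@@H](Cl)[C@H](Cl)C(C)(C)[C@@H]1C=O | intermediate
19 | propadiene (allene) | C=C=C | starting material
20 | bis(pinacolato)diboron | CC1(C)OB(OC1(C)C)B1OC(C)(C)C(C)(C)O1 | starting material
21 | 2,3-bis(4,4,5,5-tetramethyl-1,3,2-dioxaborolan-2-yl)prop-1-ene | C=C(CB1OC(C)(C)C(C)(C)O1)B1OC(C)(C)C(C)(C)O1 | intermediate
22 | allylboration adduct of 18: C6 O-pinacolborate carrying the C8 pinacolboronate (C6 epimers) | CCOC(=O)/C=C/[C@@]1(C)C[C@@H](Cl)[C@H](Cl)C(C)(C)[C@@H]1C(CC(=C)B2OC(C)(C)C(C)(C)O2)OB3OC(C)(C)C(C)(C)O3 | intermediate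
23 | ethyl 2-(2α,3β-dichloro-6-hydroxy-4,4,10-trimethyl-8-methylidene-trans-decalin-9-yl)acetate (5α-H, 9α-H, 10β-CH3; C6 epimers) | C=C1CC(O)[C@H]2C(C)(C)[C@@H](Cl)[C@H](Cl)C[C@]2(C)[C@H]1CC(=O)OCC | intermediate
24 | 2-(2α,3β-dichloro-6-hydroxy-4,4,10-trimethyl-8-methylidene-trans-decalin-9-yl)ethanol (C6 epimers) | C=C1CC(O)[C@H]2C(C)(C)[C@@H](Cl)[C@H](Cl)C[C@]2(C)[C@H]1CCO | intermediate
25 | 2-(2α,3β-dichloro-4,4,10-trimethyl-8-methylidene-6-oxo-trans-decalin-9-yl)acetaldehyde | C=C1CC(=O)[C@H]2C(C)(C)[C@@H](Cl)[C@H](Cl)C[C@]2(C)[C@H]1CC=O | intermediate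
26 | 3-cyanopropanoic acid | N#CCCC(=O)O | starting material
27 | (4R)-4-benzyl-3-(3-cyanopropanoyl)-1,3-oxazolidin-2-one | N#CCCC(=O)N1[C@H](Cc2ccccc2)COC1=O | intermediate
28 | syn aldol adduct (12S,13R) carrying the cyanomethyl group on C13 and the (R)-oxazolidinone on C16 | C=C1CC(=O)[C@H]2C(C)(C)[C@@H](Cl)[C@H](Cl)C[C@]2(C)[C@H]1C[C@H](O)[C@@H](CC#N)C(=O)N3[C@H](Cc4ccccc4)COC3=O | intermediate
29 | primary amide from hydration of the nitrile of 28 | C=C1CC(=O)[C@H]2C(C)(C)[C@@H](Cl)[C@H](Cl)C[C@]2(C)[C@H]1C[C@H](O)[C@@H](CC(N)=O)C(=O)N3[C@H](Cc4ccccc4)COC3=O | intermediate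
30 | haterumaimide B | C=C1CC(=O)[C@H]2C(C)(C)[C@@H](Cl)[C@H](Cl)C[C@]2(C)[C@H]1C[C@H](O)[C@H]1CC(=O)NC1=O | target

Total step count: 17. Longest linear sequence: 15 steps (steps 1–10, 12–14, 16 and 17); steps 11 and 15 prepare the two reagents 21 and 27.

Steps most likely to fail

Step 12. The alkenylrhodium intermediate may be protonated (protodeboronation) before it inserts into the hindered enoate next to the quaternary C10, and the allylboration of the very hindered aldehyde may be slow. The fallback sets out from 18 and comes back at 23. Indium-mediated Barbier addition of 2,3-dibromopropene to the aldehyde (In, THF/H2O, rt) should give ethyl (2E)-3-[2-(3-bromo-1-hydroxybut-3-en-1-yl)-4,5-dichloro-1,3,3-trimethylcyclohexyl]prop-2-enoate F1. Treatment with n-Bu3SnH and AIBN (benzene, 80 °C, slow addition) then generates the C8 vinyl radical, which closes ring B by 6-exo-trig addition to the enoate. C8–C9 is thus formed by a radical and not an organorhodium pathway, in two separate operations.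

Step 7. The chloronium ion may be captured by the free C6 hydroxyl (chloroetherification at C3) or by water instead of the carboxylate, and the lactone closure may be slow because a C4 methyl lies under the lactone bridge. The fallback sets out from 11 and comes back at 18, passing by 13–17. Reduction with i-Bu2AlH and Wittig reaction with 14 should give ethyl (2E)-3-[6-(hydroxymethyl)-1,5,5-trimethylcyclohex-3-en-1-yl]prop-2-enoate F2, and TEMPO/PhI(OAc)2 oxidation its aldehyde ethyl (2E)-3-[6-formyl-1,5,5-trimethylcyclohex-3-en-1-yl]prop-2-enoate F3. Direct anti-dichlorination of the ring alkene with Et4NCl3 (CH2Cl2, −78 °C) follows; the enoate is inert to electrophilic chlorine. The 2α,3β isomer requires diaxial opening of the β-chloronium ion by chloride at C2 through the half-chair with the C9 and C6 arms axial, which is less certain than the lactone-directed route.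

Step 10. The chlorosulfite may ionise with loss of configuration, eliminate, or the reagents may attack the aldehyde. The fallback sets out from 17 and comes back at 18 by two successive inversions. PPh3 and N-bromosuccinimide (CH2Cl2, 0 °C) should give the inverted bromide ethyl (2E)-3-[5-bromo-4-chloro-2-formyl-1,3,3-trimethylcyclohexyl]prop-2-enoate (2β-bromo) F4, and LiCl in DMF (40 °C) then displaces bromide from the α-face to give the 2α-chloride.

Further compounds
F1 | step 12 | ethyl (2E)-3-[2-(3-bromo-1-hydroxybut-3-en-1-yl)-4,5-dichloro-1,3,3-trimethylcyclohexyl]prop-2-enoate | CCOC(=O)/C=C/[C@@]1(C)C[C@@H](Cl)[C@H](Cl)C(C)(C)[C@@H]1C(O)CC(Br)=C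
F2 | step 7 | ethyl (2E)-3-[6-(hydroxymethyl)-1,5,5-trimethylcyclohex-3-en-1-yl]prop-2-enoate | CCOC(=O)/C=C/[C@@]1(C)CC=CC(C)(C)[C@@H]1CO
F3 | step 7 | ethyl (2E)-3-[6-formyl-1,5,5-trimethylcyclohex-3-en-1-yl]prop-2-enoate | CCOC(=O)/C=C/[C@@]1(C)CC=CC(C)(C)[C@@H]1C=O
F4 | step 10 | ethyl (2E)-3-[5-bromo-4-chloro-2-formyl-1,3,3-trimethylcyclohexyl]prop-2-enoate (2β-bromo, 3β-chloro) | CCOC(=O)/C=C/[C@@]1(C)C[C@H](Br)[C@H](Cl)C(C)(C)[C@@H]1C=O
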